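**Plan**

- Retrosynthesis: the O–O group goes back to an isopropenyl group and then to the tertiary carbinol. Ring B is cut at C1'–C2' and C5'–C6', which also opens oxepine ring D. Then follow the dienyl ether C–O bond, the ethynyl carbon, the pyrone ring (O1–C2, C2–C3) and the aryl–acyl bond C4–C4a.
- Enabling feature: ring B is a resorcinol whose C2' oxygen is the ring-D oxygen and whose C1' is bonded to chromone C2. An ethynyl group on C2 and a 1-alkoxy-3-siloxybutadiene carried on that oxygen therefore hold all six ring-B carbons.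
- Forward: ring A is olefinated and ortho-lithiated and opens the side-chain lactone to an aryl ketone. Ring C closes by Kostanecki–Robinson acylation. The 2-methyl group becomes ethynyl and the side-chain hydroxyl a siloxydienyl ether. Rings B and D then close together, and the hydroperoxide is made last.
- Stereochemistry: the single stereocentre is bought as (S)-5-oxotetrahydrofuran-2-carboxylic acid and no bond to it is ever broken. The E-alkene is set by iodine equilibration.

Key step: step 14

Assumption: hydroxy ketone 12 is drawn open-chain although it may rest partly as its five-membered hemiketal; either form should give acetate 13.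

**Step 1**
Reactants: 1 (S)-5-oxotetrahydrofuran-2-carboxylic acid
Product: 3 (S)-5-(2-hydroxypropan-2-yl)dihydrofuran-2(3H)-one, via (S)-5-oxotetrahydrofuran-2-carbonyl chloride 2 (not isolated)
Conditions: (COCl)2, cat. DMF, CH2Cl2, 0 °C to rt; evaporate; MeMgBr (2.1 equiv), THF, −78 °C; AcOH quench at −78 °C
Reagents that add atoms: methylmagnesium bromide (C[Mg]Br)
Why: Double Grignard addition to an acyl chloride: the acid chloride and the methyl ketone formed from it are both far more electrophilic than the γ-lactone at −78 °C, so both methyl groups should enter at the exocyclic carbonyl while the ring and the C–O stereocentre stay as bought.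

**Step 2**
Reactants: 3 (S)-5-(2-hydroxypropan-2-yl)dihydrofuran-2(3H)-one
Product: 4 (S)-5-[2-(triethylsilyloxy)propan-2-yl]dihydrofuran-2(3H)-one
Conditions: TESOTf, 2,6-lutidine, CH2Cl2, −78 to 0 °C
Reagents that add atoms: triethylsilyl trifluoromethanesulfonate (CC[Si](CC)(CC)OS(=O)(=O)C(F)(F)F)
Why: Silyl triflate silylation of a tertiary alcohol; the triethylsilyl ether should survive organolithium, base and buffered Lewis acid and can later be methanolysed with acid while an aryl silyl ether stays.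

**Step 3**
Reactants: 5 4-hydroxy-2,6-dimethoxybenzaldehyde
Product: 6 2,6-dimethoxy-4-(methoxymethoxy)benzaldehyde
Conditions: MOMCl, i-Pr2NEt, CH2Cl2, 0 °C to rt
Reagents that add atoms: chloromethyl methyl ether (COCCl)
Why: Williamson-type O-alkylation of the acidic para-formyl phenol; the methoxymethyl ether removes phenoxide deactivation of the aldehyde and later directs ortho-lithiation.

**Step 4**
Reactants: 6 2,6-dimethoxy-4-(methoxymethoxy)benzaldehyde; 7 isobutyltriphenylphosphonium bromide
Product: 9 1,3-dimethoxy-5-(methoxymethoxy)-2-[(Z)-3-methylbut-1-enyl]benzene, via (2-methylpropylidene)triphenylphosphorane 8 (not isolated)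
Conditions: 7, NaN(SiMe3)2, THF, 0 °C; then 6, −78 °C to rt
Reagents that add atoms: none
Why: Wittig olefination with a non-stabilised ylide, which is reactive enough for the electron-rich, doubly ortho-substituted aldehyde; kinetic control is expected to favour the Z-alkene, and the geometry is corrected in step 5.

**Step 5**
Reactants: 9 1,3-dimethoxy-5-(methoxymethoxy)-2-[(Z)-3-methylbut-1-enyl]benzene
Product: 10 1,3-dimethoxy-5-(methoxymethoxy)-2-[(E)-3-methylbut-1-enyl]benzene
Conditions: I2 (5 mol %), CH2Cl2, visible light, rt; aq. Na2S2O3 wash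
Reagents that add atoms: none
Why: Iodine-catalysed radical addition–elimination should equilibrate the styrene-type double bond to the thermodynamically preferred E isomer, in which the isopropyl group avoids the two ortho methoxy groups.

**Step 6**
Reactants: 10 1,3-dimethoxy-5-(methoxymethoxy)-2-[(E)-3-methylbut-1-enyl]benzene; 4 (S)-5-[2-(triethylsilyloxy)propan-2-yl]dihydrofuran-2(3H)-one
Product: 12 (S)-1-{2,4-dimethoxy-6-(methoxymethoxy)-3-[(E)-3-methylbut-1-enyl]phenyl}-4-hydroxy-5-methyl-5-(triethylsilyloxy)hexan-1-one, via 2,4-dimethoxy-6-(methoxymethoxy)-3-[(E)-3-methylbut-1-enyl]phenyllithium 11 (not isolated)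
Conditions: s-BuLi, TMEDA, THF, −78 °C; then 4, −78 to −40 °C; aq. NH4Cl
Reagents that add atoms: none
Why: Directed ortho-metalation at one of the two equivalent ring C–H positions (each flanked by OMe and OMOM) followed by nucleophilic acyl addition that opens the γ-lactone; the di-ortho-substituted aryl ketone is too hindered for a second addition, and the stereocentre is only released as the carbinol with retention.

**Step 7**
Reactants: 12 (S)-1-{2,4-dimethoxy-6-(methoxymethoxy)-3-[(E)-3-methylbut-1-enyl]phenyl}-4-hydroxy-5-methyl-5-(triethylsilyloxy)hexan-1-one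
Product: 13 (S)-6-{2,4-dimethoxy-6-(methoxymethoxy)-3-[(E)-3-methylbut-1-enyl]phenyl}-2-methyl-6-oxo-2-(triethylsilyloxy)hexan-3-yl acetate
Conditions: Ac2O, pyridine, cat. DMAP, CH2Cl2, rt
Reagents that add atoms: acetic anhydride (CC(=O)OC(C)=O)
Why: DMAP-catalysed acetylation traps the open-chain hydroxy ketone, removes the hemiketal equilibrium and shields the carbinol from the silyl triflate of step 8.

**Step 8**
Reactants: 13 (S)-6-{2,4-dimethoxy-6-(methoxymethoxy)-3-[(E)-3-methylbut-1-enyl]phenyl}-2-methyl-6-oxo-2-(triethylsilyloxy)hexan-3-yl acetate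
Product: 15 (S)-6-{6-hydroxy-2,4-dimethoxy-3-[(E)-3-methylbut-1-enyl]phenyl}-2-methyl-6-oxo-2-(triethylsilyloxy)hexan-3-yl acetate, via aryl trimethylsilyl ether 14 (not isolated)
Conditions: TMSOTf, 2,2'-bipyridyl, CH2Cl2, 0 °C to rt; then H2O
Reagents that add atoms: none
Why: Silyl triflate/2,2'-bipyridyl cleavage of an aryl methoxymethyl ether (an aryl silyl ether and a bipyridinium salt form and are hydrolysed by water); the buffered medium is expected to spare the tertiary triethylsilyl ether, the acetate and the styrene.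

**Step 9**
Reactants: 15 (S)-6-{6-hydroxy-2,4-dimethoxy-3-[(E)-3-methylbut-1-enyl]phenyl}-2-methyl-6-oxo-2-(triethylsilyloxy)hexan-3-yl acetate
Product: 16 3-[(S)-2-acetoxy-3-methyl-3-(triethylsilyloxy)butyl]-5,7-dimethoxy-2-methyl-6-[(E)-3-methylbut-1-enyl]-4H-chromen-4-one
Conditions: Ac2O, NaOAc, 140 °C
Reagents that add atoms: acetic anhydride (CC(=O)OC(C)=O)
Why: Kostanecki–Robinson acylation (phenol O-acetylation, acetyl transfer to the ketone α-carbon, cyclodehydration) converts an o-hydroxyaryl alkyl ketone into the 2-methyl-3-alkylchromone under acetate-buffered conditions in which silyl ether and acetate should persist.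

**Step 10**
Reactants: 16 3-[(S)-2-acetoxy-3-methyl-3-(triethylsilyloxy)butyl]-5,7-dimethoxy-2-methyl-6-[(E)-3-methylbut-1-enyl]-4H-chromen-4-one
Product: 18 3-[(S)-2-acetoxy-3-methyl-3-(triethylsilyloxy)butyl]-5,7-dimethoxy-6-[(E)-3-methylbut-1-enyl]-4-oxo-4H-chromene-2-carbaldehyde, via 2-[(E)-2-(dimethylamino)vinyl]chromone 17 (not isolated)
Conditions: Me2NCH(OMe)2 (neat), 120 °C; evaporate; NaIO4, THF/H2O, rt
Reagents that add atoms: sodium periodate ([Na+].[O-]I(=O)(=O)=O)
Why: The 2-methyl group is vinylogously activated by the pyrone carbonyl and condenses with the amide acetal to a push–pull enamine (Leimgruber–Batcho-type enamination), whose electron-rich C=C alone is cleaved by periodate, so the styrene and its allylic methine, which SeO2 might attack, are not at risk.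

**Step 11**
Reactants: 18 3-[(S)-2-acetoxy-3-methyl-3-(triethylsilyloxy)butyl]-5,7-dimethoxy-6-[(E)-3-methylbut-1-enyl]-4-oxo-4H-chromene-2-carbaldehyde
Product: 20 2-ethynyl-3-[(S)-2-hydroxy-3-methyl-3-(triethylsilyloxy)butyl]-5,7-dimethoxy-6-[(E)-3-methylbut-1-enyl]-4H-chromen-4-one, via acetoxy alkyne 19 (not isolated)
Conditions: dimethyl (1-diazo-2-oxopropyl)phosphonate, K2CO3, MeOH, 0 °C to rt; stirring continued until the acetate is methanolysed
Reagents that add atoms: dimethyl (1-diazo-2-oxopropyl)phosphonate (CC(=O)C(=[N+]=[N-])P(=O)(OC)OC)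
Why: Ohira–Bestmann modification of the Seyferth–Gilbert homologation (diazomethylphosphonate anion formed by methanolysis, addition to the aldehyde, 1,2-shift of the alkylidene carbene) should give the terminal alkyne, and the same carbonate/methanol medium then transesterifies the acetate.

**Step 12**
Reactants: 20 2-ethynyl-3-[(S)-2-hydroxy-3-methyl-3-(triethylsilyloxy)butyl]-5,7-dimethoxy-6-[(E)-3-methylbut-1-enyl]-4H-chromen-4-one; 21 but-3-yn-2-one
Product: 22 2-ethynyl-5,7-dimethoxy-6-[(E)-3-methylbut-1-enyl]-3-[(S)-3-methyl-2-{[(E)-3-oxobut-1-enyl]oxy}-3-(triethylsilyloxy)butyl]-4H-chromen-4-one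
Conditions: 21 (3 equiv), DABCO (20 mol %), CH2Cl2, 0 °C to rt
Reagents that add atoms: none
Why: Amine-catalysed oxa-Michael addition of an alcohol to a terminal ynone is expected to give the E-β-alkoxy enone; butynone is a far stronger acceptor than the vinylogous, pyrone-stabilised ethynyl group, so the alkoxide should be intercepted intermolecularly.

**Step 13**
Reactants: 22 2-ethynyl-5,7-dimethoxy-6-[(E)-3-methylbut-1-enyl]-3-[(S)-3-methyl-2-{[(E)-3-oxobut-1-enyl]oxy}-3-(triethylsilyloxy)butyl]-4H-chromen-4-one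
Product: 23 2-ethynyl-5,7-dimethoxy-6-[(E)-3-methylbut-1-enyl]-3-[(S)-3-methyl-3-(triethylsilyloxy)-2-{[(E)-3-(triisopropylsilyloxy)buta-1,3-dienyl]oxy}butyl]-4H-chromen-4-one
Conditions: TIPSOTf, Et3N, CH2Cl2, −78 to 0 °C; Et3N-deactivated silica
Reagents that add atoms: triisopropylsilyl trifluoromethanesulfonate (CC(C)[Si](OS(=O)(=O)C(F)(F)F)(C(C)C)C(C)C)
Why: Soft enolisation of the vinylogous-ester methyl ketone with silyl triflate and triethylamine is the standard preparation of 1-alkoxy-3-siloxybutadienes, and the molecule has no other enolisable position.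

**Step 14**
Reactants: 23 2-ethynyl-5,7-dimethoxy-6-[(E)-3-methylbut-1-enyl]-3-[(S)-3-methyl-3-(triethylsilyloxy)-2-{[(E)-3-(triisopropylsilyloxy)buta-1,3-dienyl]oxy}butyl]-4H-chromen-4-one
Product: 25 (S)-tetracycle (rings A–D) with 5,7-dimethoxy groups and the 6-[(E)-3-methylbut-1-enyl] group whose oxepine carbon bears C(CH3)2OSiEt3 and whose C4' bears OSi(i-Pr)3, via cyclohexa-1,4-diene cycloadduct 24 (not isolated)
Conditions: toluene (0.005 M), cat. BHT, base-washed glass, 130 °C, sealed tube; cool to 0 °C; DDQ (1.1 equiv), 2,6-di-tert-butylpyridine, 0 °C to rt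
Reagents that add atoms: none
Why: Proposed new method: a thermal normal-demand [4+2] cycloaddition in which the nucleophilic methylene terminus of the 1-alkoxy-3-siloxydiene (future C5') bonds to the alkyne terminus (C6'), the δ-electrophilic end of the C4=O/C3=C2/C≡C system, while the ether tether forces the oxygen-bearing diene terminus onto the inner alkyne carbon (C1'); DDQ then abstracts hydride from the doubly allylic C5'H2 of cyclohexa-1,4-diene 24 and the C2' proton is lost, so the ring-D oxygen is kept and the silyl enol ether becomes the C4' aryl silyl ether. The closest known reaction type is the intramolecular Diels–Alder reaction of 1-alkoxy-3-siloxybutadienes with conjugated alkynes followed by oxidative aromatisation; new here are the five-atom tether and the chromone-conjugated ethynyl dienophile. Ring B closes by the cycloaddition itself, and ring D closes as the seven-membered tether ring of a type 1 intramolecular Diels–Alder reaction (the alkyne carbon C1' is attacked in the exo sense), helped by the two sp2 tether atoms C2 and C3 that hold diene and alkyne cis. No lasting stereocentre is created: the sp3 centre at C2' of 24 is erased on aromatisation, and the side-chain stereocentre already in the tether is not touched. The step needs regioselectivity, which is secured twice (by the tether length and by matched polarity), and it needs oxidation in preference to elimination of the C2' alkoxide, which an acid-free medium (hindered pyridine, base-washed glass) and a hydride-abstracting quinone should secure.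

**Step 15**
Reactants: 25 (S)-tetracycle with C(CH3)2OSiEt3, C4' OSi(i-Pr)3 and 5,7-dimethoxy groups
Product: 26 (S)-tetracycle with free C(CH3)2OH, C4' OSi(i-Pr)3 and 5,7-dimethoxy groups
Conditions: CSA (10 mol %), MeOH/CH2Cl2, 0 °C
Reagents that add atoms: none
Why: Acid-catalysed methanolysis should remove the alkyl triethylsilyl ether much faster than the hindered aryl triisopropylsilyl ether, which is the more acid-stable of the two.

**Step 16**
Reactants: 26 (S)-tetracycle with free C(CH3)2OH, C4' OSi(i-Pr)3 and 5,7-dimethoxy groups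
Product: 27 (S)-tetracycle with C(CH3)2OH, C4' OSi(i-Pr)3, free C5 hydroxyl and C7 methoxy group
Conditions: MgI2·OEt2, toluene/Et2O, 60 °C
Reagents that add atoms: none
Why: Chelation-controlled ether cleavage: MgI2 binds between C4=O and the peri C5 methoxy oxygen and iodide dealkylates only that methyl group, leaving the C7 methyl ether, the ring-D ether and the aryl silyl ether.

**Step 17**
Reactants: 27 (S)-tetracycle with C(CH3)2OH, C4' OSi(i-Pr)3, free C5 hydroxyl and C7 methoxy group
Product: 28 (S)-tetracycle with isopropenyl group on the oxepine carbon, C4' OSi(i-Pr)3, C5 hydroxyl and C7 methoxy group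
Conditions: Burgess reagent, THF, 50 °C
Reagents that add atoms: none
Why: Burgess dehydration (syn elimination of the sulfamate ester) of the tertiary carbinol should favour the isopropenyl group for statistical and steric reasons (six methyl hydrogens against one hindered methine next to the aryloxy group), and the hydrogen-bonded C5 hydroxyl is too unreactive to be sulfamoylated.

**Step 18**
Reactants: 28 (S)-tetracycle with isopropenyl group, C4' OSi(i-Pr)3, C5 hydroxyl and C7 methoxy group
Product: 29 (S)-tetracycle with C(CH3)2OOSiEt3 on the oxepine carbon, C4' OSi(i-Pr)3, C5 hydroxyl and C7 methoxy group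
Conditions: Co(acac)2 (10 mol %), O2 (1 atm), Et3SiH, ClCH2CH2Cl, rt
Reagents that add atoms: dioxygen (O=O); triethylsilane (CC[SiH](CC)CC)
Why: Isayama–Mukaiyama silylperoxidation: a cobalt hydride transfers a hydrogen atom to the unhindered methylene terminus of the 1,1-disubstituted alkene, the tertiary radical is trapped by O2 and the peroxyl group is silylated, while the twisted, β-branched styrene is expected to react more slowly and the neighbouring stereocentre is not involved.

**Step 19**
Reactants: 29 (S)-tetracycle with C(CH3)2OOSiEt3, C4' OSi(i-Pr)3, C5 hydroxyl and C7 methoxy group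
Product: 30 CNP0171472.1
Conditions: TBAF, AcOH, THF, 0 °C
Reagents that add atoms: none
Why: Fluoride should cleave the Si–O bonds of both the silyl peroxide and the aryl silyl ether, and acetic acid buffering keeps the hydroperoxide and the phenols protonated.

**Compound list**

1 | (S)-5-oxotetrahydrofuran-2-carboxylic acid | O=C1CC[C@@H](C(=O)O)O1 | starting material
2 | (S)-5-oxotetrahydrofuran-2-carbonyl chloride | O=C1CC[C@@H](C(=O)Cl)O1 | intermediate
3 | (S)-5-(2-hydroxypropan-2-yl)dihydrofuran-2(3H)-one | O=C1CC[C@@H](C(C)(C)O)O1 | intermediate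
4 | (S)-5-[2-(triethylsilyloxy)propan-2-yl]dihydrofuran-2(3H)-one | O=C1CC[C@@H](C(C)(C)O[Si](CC)(CC)CC)O1 | intermediate
5 | 4-hydroxy-2,6-dimethoxybenzaldehyde | COc1cc(O)cc(OC)c1C=O | starting material
6 | 2,6-dimethoxy-4-(methoxymethoxy)benzaldehyde | COCOc1cc(OC)c(C=O)c(OC)c1 | intermediate
7 | isobutyltriphenylphosphonium bromide | CC(C)C[P+](c1ccccc1)(c1ccccc1)c1ccccc1.[Br-] | starting material
8 | (2-methylpropylidene)triphenylphosphorane | CC(C)C=P(c1ccccc1)(c1ccccc1)c1ccccc1 | intermediate
9 | 1,3-dimethoxy-5-(methoxymethoxy)-2-[(Z)-3-methylbut-1-enyl]benzene | COCOc1cc(OC)c(/C=C\C(C)C)c(OC)c1 | intermediate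
10 | 1,3-dimethoxy-5-(methoxymethoxy)-2-[(E)-3-methylbut-1-enyl]benzene | COCOc1cc(OC)c(/C=C/C(C)C)c(OC)c1 | intermediate
11 | 2,4-dimethoxy-6-(methoxymethoxy)-3-[(E)-3-methylbut-1-enyl]phenyllithium | [Li]c1c(OCOC)cc(OC)c(/C=C/C(C)C)c1OC | intermediate
12 | (S)-1-{2,4-dimethoxy-6-(methoxymethoxy)-3-[(E)-3-methylbut-1-enyl]phenyl}-4-hydroxy-5-methyl-5-(triethylsilyloxy)hexan-1-one | COCOc1cc(OC)c(/C=C/C(C)C)c(OC)c1C(=O)CC[C@@H](C(C)(C)O[Si](CC)(CC)CC)O | intermediate
13 | (S)-6-{2,4-dimethoxy-6-(methoxymethoxy)-3-[(E)-3-methylbut-1-enyl]phenyl}-2-methyl-6-oxo-2-(triethylsilyloxy)hexan-3-yl acetate | COCOc1cc(OC)c(/C=C/C(C)C)c(OC)c1C(=O)CC[C@@H](C(C)(C)O[Si](CC)(CC)CC)OC(C)=O | intermediate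
14 | aryl trimethylsilyl ether of 15 | C[Si](C)(C)Oc1cc(OC)c(/C=C/C(C)C)c(OC)c1C(=O)CC[C@@H](C(C)(C)O[Si](CC)(CC)CC)OC(C)=O | intermediate
15 | (S)-6-{6-hydroxy-2,4-dimethoxy-3-[(E)-3-methylbut-1-enyl]phenyl}-2-methyl-6-oxo-2-(triethylsilyloxy)hexan-3-yl acetate | Oc1cc(OC)c(/C=C/C(C)C)c(OC)c1C(=O)CC[C@@H](C(C)(C)O[Si](CC)(CC)CC)OC(C)=O | intermediate
16 | 3-[(S)-2-acetoxy-3-methyl-3-(triethylsilyloxy)butyl]-5,7-dimethoxy-2-methyl-6-[(E)-3-methylbut-1-enyl]-4H-chromen-4-one | COc1cc2oc(C)c(C[C@@H](C(C)(C)O[Si](CC)(CC)CC)OC(C)=O)c(=O)c2c(OC)c1/C=C/C(C)C | intermediate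
17 | 2-[(E)-2-(dimethylamino)vinyl] analogue of 16 | COc1cc2oc(/C=C/N(C)C)c(C[C@@H](C(C)(C)O[Si](CC)(CC)CC)OC(C)=O)c(=O)c2c(OC)c1/C=C/C(C)C | intermediate
18 | 3-[(S)-2-acetoxy-3-methyl-3-(triethylsilyloxy)butyl]-5,7-dimethoxy-6-[(E)-3-methylbut-1-enyl]-4-oxo-4H-chromene-2-carbaldehyde | COc1cc2oc(C=O)c(C[C@@H](C(C)(C)O[Si](CC)(CC)CC)OC(C)=O)c(=O)c2c(OC)c1/C=C/C(C)C | intermediate
19 | 3-[(S)-2-acetoxy-3-methyl-3-(triethylsilyloxy)butyl]-2-ethynyl-5,7-dimethoxy-6-[(E)-3-methylbut-1-enyl]-4H-chromen-4-one | COc1cc2oc(C#C)c(C[C@@H](C(C)(C)O[Si](CC)(CC)CC)OC(C)=O)c(=O)c2c(OC)c1/C=C/C(C)C | intermediate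
20 | 2-ethynyl-3-[(S)-2-hydroxy-3-methyl-3-(triethylsilyloxy)butyl]-5,7-dimethoxy-6-[(E)-3-methylbut-1-enyl]-4H-chromen-4-one | COc1cc2oc(C#C)c(C[C@@H](C(C)(C)O[Si](CC)(CC)CC)O)c(=O)c2c(OC)c1/C=C/C(C)C | intermediate
21 | but-3-yn-2-one | CC(=O)C#C | starting material
22 | 2-ethynyl-5,7-dimethoxy-6-[(E)-3-methylbut-1-enyl]-3-[(S)-3-methyl-2-{[(E)-3-oxobut-1-enyl]oxy}-3-(triethylsilyloxy)butyl]-4H-chromen-4-one | COc1cc2oc(C#C)c(C[C@@H](C(C)(C)O[Si](CC)(CC)CC)O/C=C/C(C)=O)c(=O)c2c(OC)c1/C=C/C(C)C | intermediate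
23 | 2-ethynyl-5,7-dimethoxy-6-[(E)-3-methylbut-1-enyl]-3-[(S)-3-methyl-3-(triethylsilyloxy)-2-{[(E)-3-(triisopropylsilyloxy)buta-1,3-dienyl]oxy}butyl]-4H-chromen-4-one | COc1cc2oc(C#C)c(C[C@@H](C(C)(C)O[Si](CC)(CC)CC)O/C=C/C(=C)O[Si](C(C)C)(C(C)C)C(C)C)c(=O)c2c(OC)c1/C=C/C(C)C | intermediate
24 | cyclohexa-1,4-diene cycloadduct (ring B as C1'=C6', C3'=C4'(OSi(i-Pr)3), sp3 C2' and C5'; C2' configuration not controlled and later erased) | COc1cc2oc3c(c(=O)c2c(OC)c1/C=C/C(C)C)C[C@@H](C(C)(C)O[Si](CC)(CC)CC)OC1C=C(O[Si](C(C)C)(C(C)C)C(C)C)CC=C1-3 | intermediate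
25 | (S)-tetracycle, 5,7-dimethoxy, 6-[(E)-3-methylbut-1-enyl], C(CH3)2OSiEt3 on the oxepine carbon, C4' OSi(i-Pr)3 | COc1cc2oc3c(c(=O)c2c(OC)c1/C=C/C(C)C)C[C@@H](C(C)(C)O[Si](CC)(CC)CC)Oc1cc(O[Si](C(C)C)(C(C)C)C(C)C)ccc1-3 | intermediate
26 | (S)-tetracycle as 25 with free C(CH3)2OH | COc1cc2oc3c(c(=O)c2c(OC)c1/C=C/C(C)C)C[C@@H](C(C)(C)O)Oc1cc(O[Si](C(C)C)(C(C)C)C(C)C)ccc1-3 | intermediate
27 | (S)-tetracycle as 26 with free C5 hydroxyl (C7 methoxy kept) | COc1cc2oc3c(c(=O)c2c(O)c1/C=C/C(C)C)C[C@@H](C(C)(C)O)Oc1cc(O[Si](C(C)C)(C(C)C)C(C)C)ccc1-3 | intermediate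
28 | (S)-tetracycle as 27 with isopropenyl in place of C(CH3)2OH | COc1cc2oc3c(c(=O)c2c(O)c1/C=C/C(C)C)C[C@@H](C(C)=C)Oc1cc(O[Si](C(C)C)(C(C)C)C(C)C)ccc1-3 | intermediate
29 | (S)-tetracycle as 27 with C(CH3)2OOSiEt3 | COc1cc2oc3c(c(=O)c2c(O)c1/C=C/C(C)C)C[C@@H](C(C)(C)OO[Si](CC)(CC)CC)Oc1cc(O[Si](C(C)C)(C(C)C)C(C)C)ccc1-3 | intermediate
30 | CNP0171472.1 | COc1cc2oc3c(c(=O)c2c(O)c1/C=C/C(C)C)C[C@@H](C(C)(C)OO)Oc1cc(O)ccc1-3 | target

**Step count**

Total: 19 steps. Longest linear sequence: 17 steps (steps 3–19, from 5); the lactone branch (steps 1–2) joins at step 6.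

**Steps most likely to fail**

1. Step 14 (proposed new method). The seven-membered-ring transition state may not be reached before the siloxydiene is lost by silyl transfer or oligomerisation, or the cycloadduct may aromatise by expelling the ring-D alkoxide instead of being dehydrogenated. The fallback uses known chemistry, sets out from phenol 15 and comes back at 26; ring B is brought in as a preformed arene and ring D is closed by C–O coupling. Commercial 2-bromo-4-hydroxybenzoic acid is silylated with TIPSCl and imidazole to triisopropylsilyl 2-bromo-4-(triisopropylsilyloxy)benzoate F1, whose silyl ester hydrolyses on aqueous work-up to 2-bromo-4-(triisopropylsilyloxy)benzoic acid F2. Steglich esterification of 15 with F2 (EDC, DMAP) should give the aryl ester F3. Baker–Venkataraman rearrangement (LiN(SiMe3)2, THF, −20 °C) then gives the 1,3-diketone F4. HCl in MeOH at 40 °C should cyclodehydrate F4 and methanolyse both the triethylsilyl ether and the acetate, giving the 2-(2-bromoaryl)chromone diol F5. Intramolecular Buchwald–Hartwig etherification through the secondary hydroxyl (Pd(OAc)2, 2-(di-tert-butylphosphino)-1,1'-binaphthyl, Cs2CO3, toluene, 70 °C; seven- rather than eight-membered ring) closes ring D and delivers 26.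

2. Step 18. Hydrogen-atom transfer to the styrene double bond (benzylic peroxidation) or over-reduction of the silyl peroxide may compete with reaction at the isopropenyl group. The fallback sets out from tertiary alcohol 27, bypasses steps 17 and 18 and comes back at 30. Acid-catalysed perhydrolysis of the tertiary carbinol (50% H2O2, cat. H2SO4, THF, 0 °C) places the O–O unit directly on the tertiary carbon without touching the stereocentre and should give the C4' O-triisopropylsilyl hydroperoxide F6, which is desilylated as in step 19.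

3. Step 11. During the slow methanolysis of the hindered acetate, methoxide or the liberated side-chain alkoxide may add in conjugate fashion to the newly formed ethynylchromone. The fallback sets out from 16 and comes back at 20; the ester is removed before any alkyne exists. K2CO3 in MeOH converts 16 into the hydroxy methylchromone F7. TESCl and imidazole give the bis(triethylsilyl) ether F8. Enamination and periodate cleavage as in step 10 lead through the enamine F9 to the aldehyde F10. A short Ohira–Bestmann reaction gives the bis-silylated alkyne F11, and selective acid methanolysis of the less hindered secondary silyl ether (PPTS, MeOH, 0 °C) gives 20.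

**Further compounds**

F1 | step 14 | triisopropylsilyl 2-bromo-4-(triisopropylsilyloxy)benzoate | CC(C)[Si](OC(=O)c1ccc(O[Si](C(C)C)(C(C)C)C(C)C)cc1Br)(C(C)C)C(C)C
F2 | step 14 | 2-bromo-4-(triisopropylsilyloxy)benzoic acid | OC(=O)c1ccc(O[Si](C(C)C)(C(C)C)C(C)C)cc1Br
F3 | step 14 | aryl ester of phenol 15 with F2 | O=C(Oc1cc(OC)c(/C=C/C(C)C)c(OC)c1C(=O)CC[C@@H](C(C)(C)O[Si](CC)(CC)CC)OC(C)=O)c1ccc(O[Si](C(C)C)(C(C)C)C(C)C)cc1Br
F4 | step 14 | 1,3-diketone from Baker–Venkataraman rearrangement (α-carbon configuration not controlled) | Oc1cc(OC)c(/C=C/C(C)C)c(OC)c1C(=O)C(C[C@@H](C(C)(C)O[Si](CC)(CC)CC)OC(C)=O)C(=O)c1ccc(O[Si](C(C)C)(C(C)C)C(C)C)cc1Br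
F5 | step 14 | 2-[2-bromo-4-(triisopropylsilyloxy)phenyl]-3-[(S)-2,3-dihydroxy-3-methylbutyl]-5,7-dimethoxy-6-[(E)-3-methylbut-1-enyl]-4H-chromen-4-one | COc1cc2oc(-c3ccc(O[Si](C(C)C)(C(C)C)C(C)C)cc3Br)c(C[C@@H](C(C)(C)O)O)c(=O)c2c(OC)c1/C=C/C(C)C
F6 | step 18 | (S)-tetracycle as 30 with C4' OSi(i-Pr)3 | COc1cc2oc3c(c(=O)c2c(O)c1/C=C/C(C)C)C[C@@H](C(C)(C)OO)Oc1cc(O[Si](C(C)C)(C(C)C)C(C)C)ccc1-3
F7 | step 11 | 3-[(S)-2-hydroxy-3-methyl-3-(triethylsilyloxy)butyl]-5,7-dimethoxy-2-methyl-6-[(E)-3-methylbut-1-enyl]-4H-chromen-4-one | COc1cc2oc(C)c(C[C@@H](C(C)(C)O[Si](CC)(CC)CC)O)c(=O)c2c(OC)c1/C=C/C(C)C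
F8 | step 11 | 3-[(S)-3-methyl-2,3-bis(triethylsilyloxy)butyl]-5,7-dimethoxy-2-methyl-6-[(E)-3-methylbut-1-enyl]-4H-chromen-4-one | COc1cc2oc(C)c(C[C@@H](C(C)(C)O[Si](CC)(CC)CC)O[Si](CC)(CC)CC)c(=O)c2c(OC)c1/C=C/C(C)C
F9 | step 11 | 2-[(E)-2-(dimethylamino)vinyl] analogue of F8 | COc1cc2oc(/C=C/N(C)C)c(C[C@@H](C(C)(C)O[Si](CC)(CC)CC)O[Si](CC)(CC)CC)c(=O)c2c(OC)c1/C=C/C(C)C
F10 | step 11 | 2-formyl analogue of F8 | COc1cc2oc(C=O)c(C[C@@H](C(C)(C)O[Si](CC)(CC)CC)O[Si](CC)(CC)CC)c(=O)c2c(OC)c1/C=C/C(C)C
F11 | step 11 | 2-ethynyl analogue of F8 | COc1cc2oc(C#C)c(C[C@@H](C(C)(C)O[Si](CC)(CC)CC)O[Si](CC)(CC)CC)c(=O)c2c(OC)c1/C=C/C(C)C
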